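**Retrosynthetic overview**
1. Isobutyryl alkannin ⇒ alkannin + isobutyric acid (side-chain O-acylation comes last). Alkannin ⇒ its allyl analogue + 2-methylbut-2-ene (cross-metathesis).
2. Ring B (the quinone ring) is cut at C1–C8a. This gives a hydroquinone with a (Z)-4-oxo-enal side chain, whose formyl carbon (the 3''-carbon of the terpenoid chain) closes onto the ring carbon next to the side chain, as in the cyclisation of 3''-oxidised geranylhydroquinone.
3. (Z)-Oxo-enal ⇒ 2-arylfuran + singlet oxygen. The furan is a geometry-locked, latent 1',3''-dioxygenated isoprene unit.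
4. Aryl–C1' bond ⇒ 1,4-benzoquinone + 3-furyl carbinol. The quinol nucleus is joined to the chain terminus first, like the aromatic prenylation.
5. (S)-Carbinol ⇒ furan-3-carbaldehyde + allylBpin (catalytic asymmetric allylboration). Ring order: ring A is bought as benzoquinone, and ring B is the only ring made (step 3).

Assumption: the two naphthazarin tautomers (side chain on the quinonoid or the benzenoid ring) interconvert rapidly and are written throughout as the tautomer of the target SMILES.

**Step 1**
Reactants: 1 furan-3-carbaldehyde; 2 allylboronic acid pinacol ester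
Product: 4 (1S)-1-(furan-3-yl)but-3-en-1-ol, via pinacol borate ester 3 (not isolated)
Conditions: (S)-TRIP phosphoric acid (5 mol %), toluene, −30 °C; H2O work-up
Reagents that add atoms: none
Why: Chiral-phosphoric-acid-catalysed allylboration through a closed chair transition state in which the acid binds the boronate oxygen and the formyl H, so that (S)-TRIP delivers allyl to the Si face and sets the (S)-carbinol (the (R)-acid gives (R)-carbinols from aryl aldehydes).

**Step 2**
Reactants: 4 (1S)-1-(furan-3-yl)but-3-en-1-ol; 5 1,4-benzoquinone
Product: 7 2-{4-[(1S)-1-hydroxybut-3-en-1-yl]furan-2-yl}benzene-1,4-diol, via furylquinone 6 (not isolated)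
Conditions: 5 (3 equiv), Sc(OTf)3 (5 mol %), MeCN, 0 °C → rt, dark; then aq Na2S2O4/EtOAc
Reagents that add atoms: none
Why: Lewis-acid-catalysed Friedel–Crafts-type conjugate addition of a furan to a quinone (furylation of quinones), in which the Sc(III)-activated quinone is attacked by the unhindered α-carbon C5 of the 3-substituted furan, excess 5 dehydrogenates the adduct to violet 6 and dithionite returns it to 7; the carbinol centre is not involved, the terminal alkene is far too poor a nucleophile to compete, and any C2-linked regioisomer ends in the same naphthazarin because both furan α-carbons become quinone carbonyl carbons.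

**Step 3**
Reactants: 7 2-{4-[(1S)-1-hydroxybut-3-en-1-yl]furan-2-yl}benzene-1,4-diol
Product: 11 5,8-dihydroxy-2-[(1S)-1-hydroxybut-3-en-1-yl]naphthalene-1,4-dione, via furan endoperoxide 8 (not isolated), via Z-oxoenal 9 (not isolated), via leuco tetrol 10 (not isolated)
Conditions: O2, TPP (1 mol %), white LED, CH2Cl2–EtOAc, −78 °C; Me2S (3 equiv), −78 °C → rt; MgBr2·OEt2 (2.5 equiv), Et3N (4 equiv), Ar, 0 °C → rt; then air, 0 °C; 1 M HCl work-up
Reagents that add atoms: dioxygen, O=O
Why: Proposed new method: [4+2] addition of singlet oxygen to the electron-rich 2-arylfuran (terminal alkene inert, TPP triplet too weak an oxidant for the quinol) followed by Me2S reduction is the known furan-to-cis-4-oxo-enal opening, the former furan ring fixes the Z geometry, the Mg(II) chelate between the ketone and the ortho-phenolate turns the chain so that the formyl carbon lies over the free ring carbon next to the side chain, and there the second magnesium phenolate delivers an ortho-specific hydroxyalkylation (closest known types: Casiraghi/Skattebøl magnesium-phenolate hydroxyalkylation and the intramolecular Marschalk cyclisation), after which enolisation erases the transient ring carbinol centre to give 10 and autoxidation gives the naphthazarin, the (S)-centre being a spectator throughout.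

**Step 4**
Reactants: 11 5,8-dihydroxy-2-[(1S)-1-hydroxybut-3-en-1-yl]naphthalene-1,4-dione; 12 2-methylbut-2-ene
Product: 13 alkannin, 5,8-dihydroxy-2-[(1S)-1-hydroxy-4-methylpent-3-en-1-yl]naphthalene-1,4-dione
Conditions: 12 (co-solvent), Hoveyda–Grubbs II (5 mol %), CH2Cl2, 40 °C, sealed tube, dark
Reagents that add atoms: none
Why: Olefin cross-metathesis of a terminal alkene with a large excess of 2-methylbut-2-ene turns allyl into prenyl, the electron-poor trisubstituted quinone C=C is metathesis-inert, quinones are tolerated by Ru carbenes (they even suppress Ru–H isomerisation), and the stereocentre is untouched.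

**Step 5**
Reactants: 13 alkannin; 14 2-methylpropanoic (isobutyric) acid
Product: 15 isobutyryl alkannin, (1S)-1-(5,8-dihydroxy-1,4-dioxo-1,4-dihydronaphthalen-2-yl)-4-methylpent-3-en-1-yl 2-methylpropanoate
Conditions: 14 (1.5 equiv), DCC (1.5 equiv), DMAP (0.2 equiv), CH2Cl2, 0 °C → rt, dark
Reagents that add atoms: none
Why: Steglich esterification, the established way to acylate alkannin/shikonin, touches only the side-chain alcohol because both peri-OH groups are locked in strong hydrogen bonds to the quinone carbonyls, and the C–O bond at the stereocentre is never broken, so (S) is retained.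

**Compound list**
1 | furan-3-carbaldehyde | O=Cc1ccoc1 | starting material
2 | allylboronic acid pinacol ester | C=CCB1OC(C)(C)C(C)(C)O1 | starting material
3 | 2-{[(1S)-1-(furan-3-yl)but-3-en-1-yl]oxy}-4,4,5,5-tetramethyl-1,3,2-dioxaborolane | C=CC[C@H](OB1OC(C)(C)C(C)(C)O1)c1ccoc1 | intermediate
4 | (1S)-1-(furan-3-yl)but-3-en-1-ol | C=CC[C@H](O)c1ccoc1 | intermediate
5 | 1,4-benzoquinone | O=C1C=CC(=O)C=C1 | starting material
6 | 2-{4-[(1S)-1-hydroxybut-3-en-1-yl]furan-2-yl}cyclohexa-2,5-diene-1,4-dione | C=CC[C@H](O)c1coc(C2=CC(=O)C=CC2=O)c1 | intermediate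
7 | 2-{4-[(1S)-1-hydroxybut-3-en-1-yl]furan-2-yl}benzene-1,4-diol | C=CC[C@H](O)c1coc(-c2cc(O)ccc2O)c1 | intermediate
8 | 1-(2,5-dihydroxyphenyl)-5-[(1S)-1-hydroxybut-3-en-1-yl]-2,3,7-trioxabicyclo[2.2.1]hept-5-ene (both bridgehead diastereomers) | C=CC[C@H](O)C1=CC2(c3cc(O)ccc3O)OOC1O2 | intermediate
9 | (2Z)-4-(2,5-dihydroxyphenyl)-2-[(1S)-1-hydroxybut-3-en-1-yl]-4-oxobut-2-enal | C=CC[C@H](O)/C(C=O)=C/C(=O)c1cc(O)ccc1O | intermediate
10 | 2-[(1S)-1-hydroxybut-3-en-1-yl]naphthalene-1,4,5,8-tetrol | C=CC[C@H](O)c1cc(O)c2c(O)ccc(O)c2c1O | intermediate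
11 | 5,8-dihydroxy-2-[(1S)-1-hydroxybut-3-en-1-yl]naphthalene-1,4-dione | C=CC[C@H](O)C1=CC(=O)c2c(O)ccc(O)c2C1=O | intermediate
12 | 2-methylbut-2-ene | CC=C(C)C | starting material
13 | alkannin | CC(C)=CC[C@H](O)C1=CC(=O)c2c(O)ccc(O)c2C1=O | intermediate
14 | 2-methylpropanoic acid | CC(C)C(=O)O | starting material
15 | isobutyryl alkannin | CC(C)=CC[C@H](OC(=O)C(C)C)C1=CC(=O)c2c(O)ccc(O)c2C1=O | target

**Total step count:** 5. **Longest linear sequence:** 5 (1 → 4 → 7 → 11 → 13 → 15).

**Steps most likely to fail**

Step 3 carries the highest risk.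
- The ring carbon that must attack the aldehyde is flanked by the acyl group and is only a moderate nucleophile.
- Compound 9 can drain into an O-cyclised benzofuranone or suffer retro-aldol loss of the side chain.
- Compound 10 can expel the benzylic OH if it is not oxidised at once.

The fallback sets out from 9, taken crude after the Me2S reduction, and replaces the polar closure by a radical one. Ag2O in CH2Cl2 oxidises the quinol to the acylquinone enal F1. Irradiation at 450 nm in degassed CH2Cl2 then triggers an intramolecular photo-Friedel–Crafts (Klinger-type) acylation. The excited quinone abstracts the nearby formyl hydrogen, and the acyl radical/semiquinone pair collapses at the very electrophilic ring carbon next to the acyl group. Tautomerisation gives the naphthazarin directly, without any leuco stage. This fallback comes back to the route at 11.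

Step 2 is the second risk.
- A furan without a donor group is a borderline nucleophile for activated benzoquinone.
- Bis-furylation, oligomerisation or acid ionisation of the 3-furyl carbinol (loss of ee) may win.

The fallback sets out from 4 and makes the C–C bond by metal catalysis instead of electrophilic substitution. Sterically controlled Ir-catalysed C–H borylation ([Ir(OMe)(cod)]2, dtbpy, B2pin2, THF, rt; the O-boryl group falls off on work-up) gives the C5 furylboronate F2. Pd(TFA)2 then couples F2 oxidatively with excess 5 in acetone at rt. This fallback comes back to the route at 6, which is reduced with dithionite as before.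

Step 4 is the third risk.
- The peri-hydroxyquinone can sequester ruthenium.
- The light- and heat-sensitive pigment can oligomerise during a slow metathesis.

The fallback sets out from 7 and installs the prenyl terminus before ring B exists. Cross-metathesis of 7 with 12 (phenols are well tolerated) gives the prenyl furylhydroquinone F3. Photooxygenation at −78 °C is stopped at full furan consumption, because the arylfuran reacts far faster than a trisubstituted alkene, and gives the prenyl endoperoxide F4. Me2S gives the prenyl Z-oxoenal F5, and the magnesium-phenolate closure gives leucoalkannin F6. Air oxidation brings the fallback back to the route at 13.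

**Further compounds**
F1 | step 3 | (2Z)-4-(3,6-dioxocyclohexa-1,4-dien-1-yl)-2-[(1S)-1-hydroxybut-3-en-1-yl]-4-oxobut-2-enal | C=CC[C@H](O)/C(C=O)=C/C(=O)C1=CC(=O)C=CC1=O
F2 | step 2 | (1S)-1-[5-(4,4,5,5-tetramethyl-1,3,2-dioxaborolan-2-yl)furan-3-yl]but-3-en-1-ol | C=CC[C@H](O)c1coc(B2OC(C)(C)C(C)(C)O2)c1
F3 | step 4 | 2-{4-[(1S)-1-hydroxy-4-methylpent-3-en-1-yl]furan-2-yl}benzene-1,4-diol | CC(C)=CC[C@H](O)c1coc(-c2cc(O)ccc2O)c1
F4 | step 4 | 1-(2,5-dihydroxyphenyl)-5-[(1S)-1-hydroxy-4-methylpent-3-en-1-yl]-2,3,7-trioxabicyclo[2.2.1]hept-5-ene (both bridgehead diastereomers) | CC(C)=CC[C@H](O)C1=CC2(c3cc(O)ccc3O)OOC1O2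
F5 | step 4 | (2Z)-4-(2,5-dihydroxyphenyl)-2-[(1S)-1-hydroxy-4-methylpent-3-en-1-yl]-4-oxobut-2-enal | CC(C)=CC[C@H](O)/C(C=O)=C/C(=O)c1cc(O)ccc1O
F6 | step 4 | leucoalkannin, 2-[(1S)-1-hydroxy-4-methylpent-3-en-1-yl]naphthalene-1,4,5,8-tetrol | CC(C)=CC[C@H](O)c1cc(O)c2c(O)ccc(O)c2c1O
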